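**Strategy.** Everything rests on a [3+3] disconnection of the non-aromatic ring A (C1 ring carbonyl, C2 carrying hexanoyl, C6 carrying the benzylic CH2). Its quaternary carbon C4 and the flanking oxygenated carbons C3 and C5 are a methyl(prenyl)malonyl unit; C2, C1 and C6 are the C3–C2–C1 span of nonane-2,4-dione. C4 is stereogenic only because the two arms of ring A differ, so an enantioenriched malonic half-ester chloride, whose two acyl carbons differ in reactivity, encodes it. In one flask the diketone dianion is acylated at its terminal carbon by the acid chloride and the internal carbon then closes onto the ester, forging C5–C6 and C2–C3. Mannich-type methylene bridging to the aromatic ketone completes the target.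

Key step: step 6

Assumption: the (R,R)-configured phase-transfer catalyst is taken to deliver the (R)-diester 6 (if the sense proves opposite, the (S,S)-catalyst is used instead); enolised triones are drawn in the tautomer of the target.

Step 1
Reactants: 1 2,2,5-trimethyl-1,3-dioxane-4,6-dione (methyl Meldrum's acid)
Product: 2 3-(tert-butoxy)-2-methyl-3-oxopropanoic acid (racemic)
Conditions: t-BuOH, reflux
Reagents that add atoms: tert-butanol, CC(C)(C)O
Why: Alcoholysis of the Meldrum's acid (acyl substitution with ring opening and loss of acetone) should give the malonic half-ester, whose labile stereocentre is of no consequence.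

Step 2
Reactants: 2 3-(tert-butoxy)-2-methyl-3-oxopropanoic acid; 3 2,2-diphenylethanol
Product: 4 1-tert-butyl 3-(2,2-diphenylethyl) 2-methylpropanedioate (racemic)
Conditions: DCC, DMAP (cat.), CH2Cl2, 0 → 23 °C
Reagents that add atoms: none
Why: Steglich esterification should give the mixed malonate with two esters that can be cleaved independently.

Step 3
Reactants: 4 1-tert-butyl 3-(2,2-diphenylethyl) 2-methylpropanedioate; 5 1-bromo-3-methylbut-2-ene (prenyl bromide)
Product: 6 1-tert-butyl 3-(2,2-diphenylethyl) (2R)-2-methyl-2-(3-methylbut-2-en-1-yl)propanedioate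
Conditions: (R,R)-3,4,5-trifluorophenyl-NAS bromide (N-spiro bis(binaphthyl-2,2'-dimethylene)ammonium bromide with 3,4,5-trifluorophenyl groups at the 3,3'-positions of one binaphthyl, 5 mol%), 50% aq. KOH, toluene, −40 °C
Reagents that add atoms: none
Why: In this asymmetric phase-transfer α-alkylation the chiral ammonium cation pairs with the malonate enolate and shields one face while the tert-butyl and 2,2-diphenylethyl esters differentiate the enolate termini, so prenyl bromide should be delivered to one face and set the quaternary centre as (R).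

Step 4
Reactants: 6 1-tert-butyl 3-(2,2-diphenylethyl) (2R)-2-methyl-2-(3-methylbut-2-en-1-yl)propanedioate
Product: 8 (2S)-3-(2,2-diphenylethoxy)-2-methyl-2-(3-methylbut-2-en-1-yl)-3-oxopropanoic acid, via silyl ester 7 (not isolated)
Conditions: TMSOTf, 2,6-lutidine, CH2Cl2, 0 °C; then H2O (pH 3 work-up)
Reagents that add atoms: none
Why: Silyl-triflate-mediated tert-butyl ester cleavage (alkyl–oxygen fission to isobutene and the silyl ester, hydrolysed on work-up) is non-protic and should spare both the prenyl alkene, which strong acid would lactonise onto the carboxyl group, and the primary ester; the stereocentre is untouched.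

Step 5
Reactants: 8 (2S)-3-(2,2-diphenylethoxy)-2-methyl-2-(3-methylbut-2-en-1-yl)-3-oxopropanoic acid
Product: 9 2,2-diphenylethyl (2R)-3-chloro-2-methyl-2-(3-methylbut-2-en-1-yl)-3-oxopropanoate
Conditions: 1-chloro-N,N,2-trimethylprop-1-en-1-amine (Ghosez's reagent), CH2Cl2, 0 → 23 °C; concentrate and use crude
Reagents that add atoms: Ghosez's reagent, CC(C)=C(Cl)N(C)C
Why: Acid chloride formation with an α-chloroenamine runs under neutral conditions, so no HCl should add to the prenyl alkene, and the fully substituted α-carbon excludes ketene formation or racemisation.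

Step 6
Reactants: 9 2,2-diphenylethyl (2R)-3-chloro-2-methyl-2-(3-methylbut-2-en-1-yl)-3-oxopropanoate; 10 nonane-2,4-dione
Product: 12 (4S)-2-hexanoyl-3,5-dihydroxy-4-methyl-4-(3-methylbut-2-en-1-yl)cyclohexa-2,5-dien-1-one, via triketo ester 11 (not isolated)
Conditions: 10 (2.2 equiv), LiN(iPr)2 (4.5 equiv), THF, −78 → 0 °C; then 9, −78 °C; then 23 → 50 °C; 1 M HCl
Reagents that add atoms: none
Why: Two equivalents of LiN(iPr)2 convert 10 into its 1,3-dianion (CH3 is deprotonated in preference to the chain CH2), whose terminal carbanion, the most reactive site, attacks the acid chloride of 9 at −78 °C to give triketo ester 11 as its dianion; on warming, the internal carbon between the two original carbonyls attacks the diphenylethyl ester and expels the alkoxide (Claisen/Dieckmann condensation), which forges the second ring bond. The closest known reactions are the γ-acylation of β-diketone dianions and the Claisen cyclisation of 3,5,7-triketo esters to acylphloroglucinols, here run as one [3+3] annulation. The single ring closes in a 6-exo-trig mode (6-enolendo or 6-enolexo, both favoured), driven by the stabilised enolate of the 2-acyl-1,3,5-trione. No new stereocentre is created: no bond to the quaternary carbon is made or broken, and its (S) configuration in 12 follows solely from the pairing of terminal carbon with acid chloride and internal carbon with ester. The selectivity needed is this pairing (the reverse pairing would give the enantiomer), together with C- over O-acylation and Claisen over aldol closure; it is secured by the large reactivity gap between COCl and CO2R, by the far higher nucleophilicity of the terminal carbanion with lithium as counter-ion at low temperature, and by the quaternary α-carbon, which blocks any aldol path through the ester α-position. An enol lactone formed by O-attack on the ester would be funnelled to the same carbocycle by acyl transfer under the basic conditions.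

Step 7
Reactants: 13 benzene-1,3,5-triol (phloroglucinol); 14 hexanoyl chloride
Product: 15 1-(2,4,6-trihydroxyphenyl)hexan-1-one
Conditions: AlCl3, CH2Cl2/MeNO2, 0 → 40 °C; aq. HCl
Reagents that add atoms: none
Why: Friedel–Crafts C-acylation of the symmetric triphenol should stop at the mono-ketone because the acyl group deactivates the ring.

Step 8
Reactants: 15 1-(2,4,6-trihydroxyphenyl)hexan-1-one
Product: 16 1-(2,6-dihydroxy-4-methoxyphenyl)hexan-1-one
Conditions: Me2SO4 (1.0 equiv), K2CO3 (1.0 equiv), acetone, reflux
Reagents that add atoms: dimethyl sulfate, COS(=O)(=O)OC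
Why: Williamson O-methylation should occur at the 4-hydroxyl, the most acidic one and the only one not hydrogen-bonded to the ketone.

Step 9
Reactants: 12 (4S)-2-hexanoyl-3,5-dihydroxy-4-methyl-4-(3-methylbut-2-en-1-yl)cyclohexa-2,5-dien-1-one; 16 1-(2,6-dihydroxy-4-methoxyphenyl)hexan-1-one
Product: 19 (4S)-2-hexanoyl-6-[(3-hexanoyl-2,4-dihydroxy-6-methoxyphenyl)methyl]-3,5-dihydroxy-4-methyl-4-(3-methylbut-2-en-1-yl)cyclohexa-2,5-dien-1-one, via Mannich base 17 (not isolated), via exocyclic enone 18 (not isolated)
Conditions: Me2N=CH2 I (Eschenmoser's salt, 1.05 equiv), MeCN, 0 → 23 °C; then 16 (3 equiv), 70 °C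
Reagents that add atoms: N,N-dimethylmethyleneiminium iodide (Eschenmoser's salt), C=[N+](C)C.[I-]
Why: Mannich aminomethylation of the only free enol carbon of 12, thermal loss of dimethylamine to the 2-methylene-1,3-dione and Friedel–Crafts-type conjugate addition of a free ring position of 16 (two equivalent sites, used in excess against double alkylation) should give the methylene-bridged target with the quaternary stereocentre untouched.

**Compound list**

1 | 2,2,5-trimethyl-1,3-dioxane-4,6-dione | CC1C(=O)OC(C)(C)OC1=O | starting material
2 | 3-(tert-butoxy)-2-methyl-3-oxopropanoic acid (racemic) | CC(C(=O)O)C(=O)OC(C)(C)C | intermediate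
3 | 2,2-diphenylethanol | OCC(c1ccccc1)c1ccccc1 | starting material
4 | 1-tert-butyl 3-(2,2-diphenylethyl) 2-methylpropanedioate (racemic) | CC(C(=O)OCC(c1ccccc1)c1ccccc1)C(=O)OC(C)(C)C | intermediate
5 | 1-bromo-3-methylbut-2-ene | CC(C)=CCBr | starting material
6 | 1-tert-butyl 3-(2,2-diphenylethyl) (2R)-2-methyl-2-(3-methylbut-2-en-1-yl)propanedioate | O=C(OCC(c1ccccc1)c1ccccc1)[C@@](C)(CC=C(C)C)C(=O)OC(C)(C)C | intermediate
7 | 1-(2,2-diphenylethyl) 3-(trimethylsilyl) (2R)-2-methyl-2-(3-methylbut-2-en-1-yl)propanedioate | O=C(OCC(c1ccccc1)c1ccccc1)[C@@](C)(CC=C(C)C)C(=O)O[Si](C)(C)C | intermediate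
8 | (2S)-3-(2,2-diphenylethoxy)-2-methyl-2-(3-methylbut-2-en-1-yl)-3-oxopropanoic acid | O=C(OCC(c1ccccc1)c1ccccc1)[C@@](C)(CC=C(C)C)C(=O)O | intermediate
9 | 2,2-diphenylethyl (2R)-3-chloro-2-methyl-2-(3-methylbut-2-en-1-yl)-3-oxopropanoate | O=C(OCC(c1ccccc1)c1ccccc1)[C@@](C)(CC=C(C)C)C(Cl)=O | intermediate
10 | nonane-2,4-dione | CCCCCC(=O)CC(C)=O | starting material
11 | 2,2-diphenylethyl (2S)-2-methyl-2-(3-methylbut-2-en-1-yl)-3,5,7-trioxododecanoate | O=C(OCC(c1ccccc1)c1ccccc1)[C@@](C)(CC=C(C)C)C(=O)CC(=O)CC(=O)CCCCC | intermediate
12 | (4S)-2-hexanoyl-3,5-dihydroxy-4-methyl-4-(3-methylbut-2-en-1-yl)cyclohexa-2,5-dien-1-one | CCCCCC(=O)C1=C(O)[C@@](C)(CC=C(C)C)C(O)=CC1=O | intermediate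
13 | benzene-1,3,5-triol | Oc1cc(O)cc(O)c1 | starting material
14 | hexanoyl chloride | CCCCCC(Cl)=O | starting material
15 | 1-(2,4,6-trihydroxyphenyl)hexan-1-one | CCCCCC(=O)c1c(O)cc(O)cc1O | intermediate
16 | 1-(2,6-dihydroxy-4-methoxyphenyl)hexan-1-one | CCCCCC(=O)c1c(O)cc(OC)cc1O | intermediate
17 | (4S)-6-[(dimethylamino)methyl]-2-hexanoyl-3,5-dihydroxy-4-methyl-4-(3-methylbut-2-en-1-yl)cyclohexa-2,5-dien-1-one | CCCCCC(=O)C1=C(O)[C@@](C)(CC=C(C)C)C(O)=C(CN(C)C)C1=O | intermediate
18 | (4R)-2-hexanoyl-3-hydroxy-4-methyl-4-(3-methylbut-2-en-1-yl)-6-methylidenecyclohex-2-ene-1,5-dione (same spatial arrangement as 12; the descriptor changes only formally) | CCCCCC(=O)C1=C(O)[C@@](C)(CC=C(C)C)C(=O)C(=C)C1=O | intermediate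
19 | (4S)-2-hexanoyl-6-[(3-hexanoyl-2,4-dihydroxy-6-methoxyphenyl)methyl]-3,5-dihydroxy-4-methyl-4-(3-methylbut-2-en-1-yl)cyclohexa-2,5-dien-1-one | CCCCCC(=O)C1=C(O)[C@@](C)(CC=C(C)C)C(O)=C(Cc2c(OC)cc(O)c(C(=O)CCCCC)c2O)C1=O | target

**Step count.** Total: 9 steps. Longest linear sequence: 7 steps (steps 1–6 and 9); steps 7–8 form the second branch.

**Steps most likely to fail**

1. Step 6. O-acylation of the diketone dianion, or acylation at its internal carbon, may compete; the latter, after ring closure, would deliver the mirror-image ring and erode the enantiomeric purity. Proton transfer from the product may also quench the dianion, and ring closure may stall at the open-chain stage. Fallback, from 8 back to 12: acid 8 would be converted with carbonyldiimidazole (THF, 23 °C) into 2,2-diphenylethyl (2S)-3-(1H-imidazol-1-yl)-2-methyl-2-(3-methylbut-2-en-1-yl)-3-oxopropanoate F1, a milder and more C-selective acyl donor. F1 would be added to the dianion of 10 (LiN(iPr)2, THF, −78 °C) and the triketo ester 11 isolated after a buffered work-up. The ring would then be closed in a separate operation under thermodynamic alkoxide conditions (KOt-Bu, potassium tert-butoxide, THF, 0 → 23 °C) to give 12.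

2. Step 9. The exocyclic enone may be intercepted by unreacted 12 (homo-coupling), may dimerise by hetero-Diels–Alder reaction, or may alkylate 16 twice. Fallback, from 16 back to 19: Vilsmeier–Haack formylation of 16 (POCl3, DMF, 0 → 23 °C; aqueous hydrolysis) would give 3-hexanoyl-2,4-dihydroxy-6-methoxybenzaldehyde F2. An organocatalytic three-component reductive alkylation of 12 with F2 (diethyl 2,6-dimethyl-1,4-dihydropyridine-3,5-dicarboxylate, L-proline cat., CH2Cl2, 23 °C) would then proceed by Knoevenagel condensation and conjugate hydride transfer to give 19 directly. The one-carbon bridge is then fixed on the aromatic partner, so no homo-coupling is possible.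

3. Step 3. Facial discrimination in the ion pair may be insufficient with the small, reactive prenyl bromide, or the sense of induction may differ from that assumed. Fallback, from 4 back to 6: alkylation of 4 with 5 under achiral phase-transfer conditions (Bu4NBr, 50% aq. KOH, toluene, 0 °C) would give racemic 1-tert-butyl 3-(2,2-diphenylethyl) 2-methyl-2-(3-methylbut-2-en-1-yl)propanedioate F3. Preparative supercritical-fluid chromatography on a polysaccharide chiral stationary phase would then separate 6 from its enantiomer, 1-tert-butyl 3-(2,2-diphenylethyl) (2S)-2-methyl-2-(3-methylbut-2-en-1-yl)propanedioate F4, which is set aside.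

**Further compounds**

F1 | step 6 | 2,2-diphenylethyl (2S)-3-(1H-imidazol-1-yl)-2-methyl-2-(3-methylbut-2-en-1-yl)-3-oxopropanoate | O=C(OCC(c1ccccc1)c1ccccc1)[C@@](C)(CC=C(C)C)C(=O)n1ccnc1
F2 | step 9 | 3-hexanoyl-2,4-dihydroxy-6-methoxybenzaldehyde | CCCCCC(=O)c1c(O)cc(OC)c(C=O)c1O
F3 | step 3 | racemic 1-tert-butyl 3-(2,2-diphenylethyl) 2-methyl-2-(3-methylbut-2-en-1-yl)propanedioate | O=C(OCC(c1ccccc1)c1ccccc1)C(C)(CC=C(C)C)C(=O)OC(C)(C)C
F4 | step 3 | 1-tert-butyl 3-(2,2-diphenylethyl) (2S)-2-methyl-2-(3-methylbut-2-en-1-yl)propanedioate | O=C(OCC(c1ccccc1)c1ccccc1)[C@](C)(CC=C(C)C)C(=O)OC(C)(C)C
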